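**Numbering used throughout.** 1 = 2,6-dibromo-1,4-benzoquinone; 2 = 2,4-dibromophenol; 3 = potassium 2,4-dibromophenoxide; 4 = 3,5-dibromo-2-(2,4-dibromophenoxy)-1,4-benzoquinone; 5 = 3,5-dibromo-2-(2,4-dibromophenoxy)benzene-1,4-diol; 6 = the 1-O-pivalate of 5; 7 = the 4-O-methyl ether of 6; 8 = the target. Ring A carries the locants of the target (C1 OH, C2 O-aryl, C3 Br, C4 OMe, C5 Br, C6 H), and these locants are also used for the corresponding atoms of 1 and 4–7.

## Analysis of the target

The target 8 is a tetrabrominated diaryl ether in which ring A is a pentasubstituted benzene (C1 OH, C2 O-aryl, C3 Br, C4 OMe, C5 Br, C6 H) and ring B is a 2,4-dibromophenyl group on the oxygen at C2. There is no stereocentre and no ring fusion, and the only bond joining the two halves is O–C2. Four aryl C–Br bonds must survive, which rules out organolithium reagents, zerovalent palladium, dissolving metals and hydrogenolysis anywhere in the route. Ring A is a hydroquinone monomethyl ether and is easily oxidised once its phenol is ionised. The synthesis is hard for three reasons: the O–C2 bond is flanked by OH and Br on ring A and by Br on ring B; the para oxygens at C1 and C4 must be told apart (free OH against OMe); and the four bromines must sit at defined positions while C6 and C6' stay free. The strategy rests on the para relation of the C1 and C4 oxygens: ring A is at the hydroquinone oxidation level, and its quinone form 1 already carries the bromines at C3 and C5 and turns C2 from a nucleophilic arene carbon into an electrophilic enone β-carbon. Ring B with its oxygen is simply 2.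

## Retrosynthetic reasoning

8 ⇒ 7. The last bond cut is the acyl–O1 bond of a pivalate. The free C1 phenol is revealed last, so that the oxidation-prone 4-methoxyphenol is never exposed to base and an alkylating agent together. The forward step is a plain ester cleavage that must leave four aryl bromides and two ethers alone.

7 ⇒ 6. The O4–CH3 bond is cut. In 6 the only free hydroxyl is the one between the bromines at C3 and C5, so the forward methylation has no site selectivity to solve. It only has to alkylate a hindered, weakly basic phenoxide with a small electrophile.

6 ⇒ 5. The acyl–O1 bond is cut again, this time as the step that differentiates the two hydroxyls of 5. The C4 hydroxyl is the more acidic, but a rough estimate from substituent increments (two ortho bromines against two meta bromines plus an ortho aryloxy group) puts the gap at only one to two pKa units. Its anion is also the more hindered and the weaker nucleophile, so a direct monomethylation steered by acidity alone is not secure. The steric difference is larger and points the other way: O1 has a hydrogen at C6 on one side, whereas O4 sits between two bromines. A bulky acyl group is therefore placed on O1 first. This costs two steps, but each rests on a clear basis.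

5 ⇒ 1 + 2 (through 3 and 4). The O–C2 bond is cut. This is the only cut that leaves two simple pieces already holding all four bromines in place. In normal polarity both ends are nucleophilic, and a metal-mediated coupling would need a leaving group at C2 between two substituents and would have to spare four C–Br bonds. Raising ring A to quinone 1 reverses the polarity of C2. The forward reaction must make the phenoxide 3 add through oxygen to a CH carbon of 1 and not to a bromine-bearing carbon with loss of that bromine. It must stop after one addition, and it must finish with all material at the hydroquinone level 5.

## Alternatives that were turned down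

Alternative 1: Ring A is taken apart into three pieces by cutting C3–C4, C1–C2 and C1–C6, which leads back to a chromium carbene complex A1, an aryloxyalkyne A2 and a carbonyl ligand of A1. In the forward direction pentacarbonyl[methoxy((E)-2-trimethylsilylvinyl)carbene]chromium (A1) and 2,4-dibromo-1-(ethynyloxy)benzene (A2) combine with one carbonyl ligand in a Dötz benzannulation. After a carbon-to-oxygen silyl shift this should give [2-(2,4-dibromophenoxy)-4-methoxyphenoxy]trimethylsilane (A3).
- For: the two ring A oxygens arrive differentiated (OMe from the carbene carbon of A1, O-silyl from the carbonyl ligand), and the hindered ether bond is brought in with A2. On both points it is stronger than the chosen route, which needs a protection detour.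
- Against: A3 has no bromine on ring A. Later bromination at C3 and C5 must compete with C6, which lies ortho to the C1 oxygen, and C3 is wedged between two oxygen substituents. The usual access to aryl ethynyl ethers such as A2 uses alkyllithium bases, which exchange aryl bromides. A1 is consumed in stoichiometric amount, and the insertion regiochemistry of an ynol ether such as A2 is not secured.
- Comparison: the preparation of A1 and of A2, the annulation, desilylation and bromination add up to a clearly longer sequence. The chosen strategy instead buys all four bromines in position and has one selectivity question in one bond-forming event.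

Alternative 2: All four C–Br bonds are cut. In the forward direction constant-current electrolysis of a bromide electrolyte in acetic acid in an undivided cell generates the brominating agent at the anode in the presence of 4-methoxy-2-phenoxyphenyl pivalate (A4). It should substitute C5, C4', C3 and C2' to give 3,5-dibromo-2-(2,4-dibromophenoxy)-4-methoxyphenyl pivalate (A5), which has the constitution of 7.
- For: A4 is a halogen-free diaryl ether that can be made by ordinary coupling chemistry, the oxygens are already differentiated, no quinone is handled, and A5 is one deprotection from the target. On handling and on oxygen differentiation it is as strong as or stronger than the chosen route.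
- Against: exactly four of six activated positions of A4 must react. The fourth bromine has to enter the hindered C3 of an already brominated ring A in competition with C6' of ring B and C6 of ring A, and nothing in A4 decides this. Mixtures of tri-, tetra- and pentabromides of very similar polarity are the likely result.
- Comparison: the step count is similar. The chosen strategy replaces an open regiochemical problem over two rings by a single binary choice (CH against C–Br carbon) and fixes the bromine positions by the choice of 1 and 2.

Alternative 3: The C4–C5 bond of ring A is cut and ring A is traced back to a four-membered ring. In the forward direction racemic 3-(2,4-dibromophenoxy)-4-(tert-butyldimethylsilyloxy)-4-vinylcyclobut-2-en-1-one (A6) is heated. It should open to a dienylketene, which closes by forming C4–C5 and tautomerises to 4-(tert-butyldimethylsilyloxy)-3-(2,4-dibromophenoxy)phenol (A7).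
- For: the key step needs no reagent, the substitution pattern is dictated by A6, and the oxygens come out differentiated (free OH at the future C4, O-silyl at the future C1). The free hydroxyl of A7 would also direct a later dibromination to C3 and C5. On oxygen differentiation it is stronger than the chosen route.
- Against: A6 has to be built from 3-(2,4-dibromophenoxy)cyclobut-3-ene-1,2-dione (A8). This needs a vinyl organometallic to add to one of the two carbonyls of A8 without displacing the aryloxy group or touching the aryl bromides, followed by silylation of a tertiary alcohol. The stereocentre of A6 is made only to be destroyed. A7 still lacks both ring A bromines and the methyl group.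
- Comparison: at least seven steps against four. The chosen route accepts one protection/deprotection pair in exchange for commercial, fully brominated building blocks.

Key step: step 1

Assumption: 1 and 2 are taken as catalogue chemicals and used as purchased.

## Route

Step 1
Reactants: 1 2,6-dibromo-1,4-benzoquinone; 2 2,4-dibromophenol
Product: 5 3,5-dibromo-2-(2,4-dibromophenoxy)benzene-1,4-diol, via potassium 2,4-dibromophenoxide 3 (not isolated), via 3,5-dibromo-2-(2,4-dibromophenoxy)-1,4-benzoquinone 4 (not isolated)
Conditions: 2, KOtBu (1.0 equiv), THF, 0 °C; added over 1 h to 1 (2.2 equiv), MeCN, −30 → 0 °C, Ar, dark; then aq. Na2S2O4, EtOAc; 1 M HCl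
Reagents that add atoms: none
Why: Phenoxide 3 attacks through oxygen at one of the two hydrogen-bearing carbons of 1 (the future C2), which is the β-carbon of the enone ending in the bromine-flanked carbonyl (future C4), so the charge arrives on O4 as an α-bromo enolate, and transfer of the C2 proton (tBuOH as shuttle) aromatises the adduct to the potassium salt of 5. The surplus of 1, which should be the stronger oxidant, converts this electron-rich salt into quinone 4, and Na2S2O4 returns all of it to 5 at work-up, so the product is collected at a single oxidation level. The closest known reaction type is the conjugate (oxidative) addition of phenoxides, alkoxides, amines and thiolates to 1,4-benzoquinones, and the nearest analogy is the hydration of 2,6-dihalo-1,4-benzoquinones, in which the oxygen nucleophile enters at the CH carbon and both halogens stay. No ring is closed and no stereocentre is formed. The critical selectivity is attack at CH against addition–elimination at a C–Br carbon: the CH carbon is unhindered, its enolate is held by the more electron-poor carbonyl between two bromines, and the ortho-brominated phenoxide is a bulky nucleophile that should avoid the bromine-bearing carbon, which low temperature should reinforce. The two CH carbons of 1 are related by the mirror plane through both carbonyls, so CH attack can give only one constitution. A second addition at the remaining CH of 4 is held back by adding 3 slowly to an excess of 1, the more electrophilic quinone, and attack through a ring carbon of 3 is disfavoured because its para and one ortho position are blocked, the ring is deactivated by two bromines, and the potassium salt in MeCN reacts at oxygen.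

Step 2
Reactants: 5 3,5-dibromo-2-(2,4-dibromophenoxy)benzene-1,4-diol
Product: 6 3,5-dibromo-2-(2,4-dibromophenoxy)-4-hydroxyphenyl 2,2-dimethylpropanoate
Conditions: PivCl (1.05 equiv), pyridine (3 equiv), CH2Cl2, −20 → 0 °C, Ar
Reagents that add atoms: pivaloyl chloride, CC(C)(C)C(=O)Cl
Why: Sterically controlled O-acylation of a phenol through the N-pivaloylpyridinium ion. The C1 hydroxyl has the hydrogen at C6 on one side, whereas the C4 hydroxyl lies between the bromines at C3 and C5, is the weaker nucleophile as the more acidic phenol and is hardly ionised by pyridine, so the bulky acyl group should go to O1 and a second acylation should be slow.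

Step 3
Reactants: 6 3,5-dibromo-2-(2,4-dibromophenoxy)-4-hydroxyphenyl 2,2-dimethylpropanoate
Product: 7 3,5-dibromo-2-(2,4-dibromophenoxy)-4-methoxyphenyl 2,2-dimethylpropanoate
Conditions: MeI (3 equiv), K2CO3 (1.5 equiv), dry DMF, rt, Ar
Reagents that add atoms: iodomethane, CI
Why: Williamson ether synthesis on the only free hydroxyl; K2CO3 should ionise this acidic 2,6-dibromophenol completely and the small electrophile MeI is little hindered by the two ortho bromines. The hindered pivalate is inert to anhydrous carbonate.

Step 4
Reactants: 7 3,5-dibromo-2-(2,4-dibromophenoxy)-4-methoxyphenyl 2,2-dimethylpropanoate
Product: 8 3,5-dibromo-2-(2,4-dibromophenoxy)-4-methoxyphenol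
Conditions: NaOMe (2 equiv), MeOH–THF, 0 °C → rt, Ar; then 1 M HCl
Reagents that add atoms: none
Why: Base-mediated transesterification (methanolysis) of an aryl ester; methoxide adds to the pivaloyl carbonyl and expels the aryloxide, a good leaving group because of the two meta bromines and the ortho aryloxy group. Aryl bromides, the methyl ether and the diaryl ether are inert to NaOMe at room temperature, and acidification should give 8.

## Compound list

1 | 2,6-dibromo-1,4-benzoquinone (2,6-dibromocyclohexa-2,5-diene-1,4-dione) | O=C1C=C(Br)C(=O)C(Br)=C1 | starting material
2 | 2,4-dibromophenol | Oc1ccc(Br)cc1Br | starting material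
3 | potassium 2,4-dibromophenoxide | [K+].[O-]c1ccc(Br)cc1Br | intermediate
4 | 3,5-dibromo-2-(2,4-dibromophenoxy)-1,4-benzoquinone | O=C1C=C(Br)C(=O)C(Br)=C1Oc1ccc(Br)cc1Br | intermediate
5 | 3,5-dibromo-2-(2,4-dibromophenoxy)benzene-1,4-diol | Oc1cc(Br)c(O)c(Br)c1Oc1ccc(Br)cc1Br | intermediate
6 | 3,5-dibromo-2-(2,4-dibromophenoxy)-4-hydroxyphenyl 2,2-dimethylpropanoate | CC(C)(C)C(=O)Oc1cc(Br)c(O)c(Br)c1Oc1ccc(Br)cc1Br | intermediate
7 | 3,5-dibromo-2-(2,4-dibromophenoxy)-4-methoxyphenyl 2,2-dimethylpropanoate | COc1c(Br)cc(OC(=O)C(C)(C)C)c(Oc2ccc(Br)cc2Br)c1Br | intermediate
8 | 3,5-dibromo-2-(2,4-dibromophenoxy)-4-methoxyphenol (no stereocentre) | COc1c(Br)cc(O)c(Oc2ccc(Br)cc2Br)c1Br | target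

## Step count and least certain steps

Total: 4 steps. Longest linear sequence: 4 steps (from 1 or from 2, which meet in step 1).

Step 1 (key step). The most likely failure is displacement of a ring bromine by addition–elimination at a C–Br carbon of 1 in competition with addition at CH. Over-addition to 4 and electron transfer between 3 and 1 are lesser losses. Both modes are open to a β-halo enone and only the balance of hindrance and enolate stability separates them. The fallback gives up the quinone, makes the ether by nucleophilic aromatic substitution and makes the C1 hydroxyl by Baeyer–Villiger oxidation. It sets out from 2 and comes back to the route at 8. Commercial 2-fluoro-4-hydroxybenzaldehyde F1 is brominated at both positions ortho to the hydroxyl (Br2, NaOAc, AcOH) to 3,5-dibromo-2-fluoro-4-hydroxybenzaldehyde F2. This is O-methylated (MeI, K2CO3, DMF) to 3,5-dibromo-2-fluoro-4-methoxybenzaldehyde F3. Phenol 2 with K2CO3 in DMF at 80 °C then displaces the fluoride, which is activated by the ortho formyl group, to give 3,5-dibromo-2-(2,4-dibromophenoxy)-4-methoxybenzaldehyde F4. Oxidation with mCPBA in CH2Cl2 should give 3,5-dibromo-2-(2,4-dibromophenoxy)-4-methoxyphenyl formate F5 by aryl migration, and hydrolysis (KOH, MeOH–H2O; then HCl) gives 8.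

Step 2. The risk is acylation at the hindered O4 or at both oxygens, if ion pairing of the more acidic hydroxyl with the base raises its reactivity more than the bromines lower it. The fallback drops the protecting group and uses kinetic acidity in place of steric control. It sets out from 5 and comes back at 8: slow addition of about one equivalent of Me3SiCHN2 in toluene–MeOH at 0 °C should methylate the more acidic C4 hydroxyl first, because proton transfer to the diazoalkane is rate-limiting, and the reaction is stopped before the C1 hydroxyl is touched. This fallback makes no new compound (F0).

Step 3. The risk is sluggish alkylation of the hindered, weakly basic phenoxide, with loss or transfer of the pivaloyl group during a long exposure to base. The fallback is a Mitsunobu etherification under neutral conditions (MeOH, PPh3, diisopropyl azodicarboxylate, THF, 0 °C → rt), for which an acidic phenol is a good pronucleophile. It sets out from 6 and comes back at 7 and makes no new compound (F0).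

Step 4. The risk is incomplete methanolysis of the hindered ester, or air oxidation of the liberated electron-rich phenoxide in basic methanol. The fallback is reductive cleavage with iBu2AlH (2.5 equiv) in toluene at −78 °C, with acidic work-up. It sets out from 7 and comes back at 8, keeps the phenol as an aluminium phenoxide until acidification, and makes no new compound (F0).

## Further compounds

F1 | step 1 | 2-fluoro-4-hydroxybenzaldehyde | O=Cc1ccc(O)cc1F
F2 | step 1 | 3,5-dibromo-2-fluoro-4-hydroxybenzaldehyde | O=Cc1cc(Br)c(O)c(Br)c1F
F3 | step 1 | 3,5-dibromo-2-fluoro-4-methoxybenzaldehyde | COc1c(Br)cc(C=O)c(F)c1Br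
F4 | step 1 | 3,5-dibromo-2-(2,4-dibromophenoxy)-4-methoxybenzaldehyde | COc1c(Br)cc(C=O)c(Oc2ccc(Br)cc2Br)c1Br
F5 | step 1 | 3,5-dibromo-2-(2,4-dibromophenoxy)-4-methoxyphenyl formate | COc1c(Br)cc(OC=O)c(Oc2ccc(Br)cc2Br)c1Br
F0 | step 2 | none | none
F0 | step 3 | none | none
F0 | step 4 | none | none
A1 | alternative 1 | pentacarbonyl[methoxy((E)-2-trimethylsilylvinyl)carbene]chromium | COC(/C=C/[Si](C)(C)C)=[Cr](=C=O)(=C=O)(=C=O)(=C=O)=C=O
A2 | alternative 1 | 2,4-dibromo-1-(ethynyloxy)benzene | C#COc1ccc(Br)cc1Br
A3 | alternative 1 | [2-(2,4-dibromophenoxy)-4-methoxyphenoxy]trimethylsilane | COc1ccc(O[Si](C)(C)C)c(Oc2ccc(Br)cc2Br)c1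
A4 | alternative 2 | 4-methoxy-2-phenoxyphenyl pivalate | COc1ccc(OC(=O)C(C)(C)C)c(Oc2ccccc2)c1
A5 | alternative 2 | 3,5-dibromo-2-(2,4-dibromophenoxy)-4-methoxyphenyl pivalate | COc1c(Br)cc(OC(=O)C(C)(C)C)c(Oc2ccc(Br)cc2Br)c1Br
A6 | alternative 3 | racemic 3-(2,4-dibromophenoxy)-4-(tert-butyldimethylsilyloxy)-4-vinylcyclobut-2-en-1-one | O=C1C=C(Oc2ccc(Br)cc2Br)C1(O[Si](C)(C)C(C)(C)C)C=C
A7 | alternative 3 | 4-(tert-butyldimethylsilyloxy)-3-(2,4-dibromophenoxy)phenol | Oc1ccc(O[Si](C)(C)C(C)(C)C)c(Oc2ccc(Br)cc2Br)c1
A8 | alternative 3 | 3-(2,4-dibromophenoxy)cyclobut-3-ene-1,2-dione | O=C1C=C(Oc2ccc(Br)cc2Br)C1=O
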